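**Plan**

- Retrosynthesis: the O–Si bond is cut last. Then the ring bond C3–C4 is cut while C4 is joined to C6, which folds the cyclohexenone (C1 C=O, C2 C–OMe, C3 =CH, C4 CH–O, C5 CH–farnesyl, C6 CH–Me) into a 2-silyloxycyclopropyl 1-methoxyvinyl ketone. Further cuts: C1–C2 (acyl plus vinyllithium), C6–CH3, the cyclopropane bonds C6–C4 and C6–C5 (carbene plus enol ether), and the CH2–CH2 bond beside the farnesyl unit.
- Enabling feature: C4 carries a donor oxygen and C6 lies alpha to the C1 ketone, so a C4–C6 bond is the push–pull bond of a donor–acceptor cyclopropane C4–C5–C6. C3 is the nucleophilic end of the C2 methoxy enol ether and closes the six-membered ring C1–C6 when it adds to C4.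
- Forward: the chain comes first (farnesyl bromide, ester, aldehyde, (Z)-silyl enol ether), then the three-membered ring, the C6 methyl and the C2–C3 unit. The cyclohexenone, the only ring of the target, arises in the penultimate step by ring-opening cyclisation.
- Stereochemistry: 2E,6E is bought with farnesyl bromide. C5 is set by copper–bis(oxazoline) cyclopropanation and is the one centre carried through. C4 is set in the ring closure (allylic strain plus an outward silyloxy group) and C6 by base equilibration to the trans isomer.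

Key step: step 8

Remarks: ring atoms keep the numbering above throughout; "farnesyl" means (2E,6E)-3,7,11-trimethyldodeca-2,6,10-trien-1-yl and TIPS means triisopropylsilyl. The sense of induction in step 4 is assumed to follow that known for styrene with the same ligand (carbene carbon R); if it proves opposite, the (R,R)-ligand is used.

**Route**

Step 1
Reactants: 1 (2E,6E)-farnesyl bromide; 2 tert-butyl acetate
Product: 4 tert-butyl (4E,8E)-5,9,13-trimethyltetradeca-4,8,12-trienoate, via lithium enolate of tert-butyl acetate 3 (not isolated)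
Conditions: 2 (1.3 equiv), LiN(iPr)2, THF, −78 °C; then 1, DMPU, −78 → 0 °C
Reagents that add atoms: none
Why: Alkylation of a lithium ester enolate at the primary allylic carbon of 1 (SN2) is a standard two-carbon homologation; the tert-butyl ester enolate does not self-condense, the excess of enolate suppresses double alkylation, and the 2E,6E geometry is not touched.

Step 2
Reactants: 4 tert-butyl (4E,8E)-5,9,13-trimethyltetradeca-4,8,12-trienoate
Product: 6 (4E,8E)-5,9,13-trimethyltetradeca-4,8,12-trienal, via diisobutylaluminium hemiacetal 5 (not isolated)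
Conditions: iBu2AlH (1.1 equiv), CH2Cl2, −78 °C; then aq. KNaC4H4O6
Reagents that add atoms: none
Why: Partial ester reduction with iBu2AlH at −78 °C stops at the aluminium hemiacetal 5, which releases the aldehyde only on aqueous work-up, and the isolated trisubstituted alkenes are inert to the hydride.

Step 3
Reactants: 6 (4E,8E)-5,9,13-trimethyltetradeca-4,8,12-trienal
Product: 7 triisopropyl{[(1Z,4E,8E)-5,9,13-trimethyltetradeca-1,4,8,12-tetraen-1-yl]oxy}silane
Conditions: TIPSOTf (1.2 equiv), Et3N (2 equiv), CH2Cl2, 0 °C → rt; chromatography on Et3N-deactivated silica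
Reagents that add atoms: triisopropylsilyl trifluoromethanesulfonate, CC(C)[Si](OS(=O)(=O)C(F)(F)F)(C(C)C)C(C)C
Why: Soft enolisation and O-silylation of an aldehyde with a silyl triflate and a tertiary amine (silyl enol ether formation) is expected to favour the (Z)-isomer, which places the chain cis to the silyloxy group; no stereocentre is formed.

Step 4
Reactants: 7 triisopropyl{[(1Z,4E,8E)-5,9,13-trimethyltetradeca-1,4,8,12-tetraen-1-yl]oxy}silane; 8 ethyl diazoacetate
Product: 9 ethyl (1R,2R,3R)-3-farnesyl-2-[(triisopropylsilyl)oxy]cyclopropane-1-carboxylate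
Conditions: (CuOTf)2·C6H6 (1 mol%), 2,2'-(propane-2,2-diyl)bis[(4S)-4-tert-butyl-4,5-dihydro-1,3-oxazole] (2.2 mol%), CH2Cl2, 0 °C → rt; 8 (1.3 equiv) added by syringe pump over 10 h
Reagents that add atoms: none
Why: Copper–bis(oxazoline)-catalysed carbene transfer from a diazoacetate to a silyl enol ether (asymmetric cyclopropanation) should take place at the electron-rich enol ether in preference to the three unactivated trisubstituted alkenes; the ester goes exo (trans to both cis substituents of the Z-alkene), the cis relation of OTIPS and chain is inherited from the alkene geometry, and the C2-symmetric ligand selects the carbene face, which fixes 3R at the chain-bearing carbon (the later C5).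

Step 5
Reactants: 9 ethyl (1R,2R,3R)-3-farnesyl-2-[(triisopropylsilyl)oxy]cyclopropane-1-carboxylate
Product: 11 ethyl (1S,2R,3R)-3-farnesyl-1-methyl-2-[(triisopropylsilyl)oxy]cyclopropane-1-carboxylate, via lithium ester enolate 10 (not isolated)
Conditions: LiN(iPr)2 (1.2 equiv), THF, −78 °C; then MeI (3 equiv), −78 → −40 °C
Reagents that add atoms: iodomethane, CI
Why: 2-Silyloxycyclopropanecarboxylates are deprotonated at −78 °C to ring-intact ester enolates, and enolate alkylation with MeI should occur on the face away from the two cis substituents (methyl trans to OTIPS and chain); the configuration of this carbon is of no consequence because it becomes planar in step 8.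

Step 6
Reactants: 11 ethyl (1S,2R,3R)-3-farnesyl-1-methyl-2-[(triisopropylsilyl)oxy]cyclopropane-1-carboxylate
Product: 12 (1S,2R,3R)-3-farnesyl-N-methoxy-N,1-dimethyl-2-[(triisopropylsilyl)oxy]cyclopropane-1-carboxamide
Conditions: MeNH(OMe)·HCl (3 equiv), iPrMgCl (6 equiv), THF, −20 → 0 °C
Reagents that add atoms: N,O-dimethylhydroxylamine hydrochloride, CNOC.Cl
Why: Aminolysis of an ester by the chloromagnesium amide of N,O-dimethylhydroxylamine (Weinreb amide formation) is basic but not Lewis acidic, so the silyloxycyclopropane should survive, and the substrate has no alpha hydrogen to lose.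

Step 7
Reactants: 12 (1S,2R,3R)-3-farnesyl-N-methoxy-N,1-dimethyl-2-[(triisopropylsilyl)oxy]cyclopropane-1-carboxamide; 13 methyl vinyl ether
Product: 16 1-{(1S,2R,3R)-3-farnesyl-1-methyl-2-[(triisopropylsilyl)oxy]cyclopropyl}-2-methoxyprop-2-en-1-one, via 1-methoxyvinyllithium 14 (not isolated), via lithium tetrahedral adduct 15 (not isolated)
Conditions: 13 (2.5 equiv), tBuLi (2 equiv), THF, −78 → 0 °C; then 12, −78 °C; pH 7 phosphate buffer; chromatography on Et3N-deactivated silica
Reagents that add atoms: none
Why: Alpha-lithiation of methyl vinyl ether followed by acylation with the amide (Weinreb ketone synthesis) stops at the ketone because the chelated adduct 15 collapses only on the neutral aqueous quench; the cyclopropane stereocentres are not involved.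

Step 8
Reactants: 16 1-{(1S,2R,3R)-3-farnesyl-1-methyl-2-[(triisopropylsilyl)oxy]cyclopropyl}-2-methoxyprop-2-en-1-one
Product: 20 (4R,5R,6R)-5-farnesyl-2-methoxy-6-methyl-4-[(triisopropylsilyl)oxy]cyclohex-2-en-1-one, via ring-opened zwitterion 17 (not isolated), via cyclic dienol 18 (not isolated), via C6-epimeric ketone mixture 19 (not isolated)
Conditions: Sc(OTf)3 (10 mol%), 2,6-di-tert-butyl-4-methylpyridine (20 mol%), CH2Cl2, −40 → 0 °C; then DBU (0.3 equiv), 0 °C → rt
Reagents that add atoms: none
Why: Sc(OTf)3 binds the ketone/methoxy chelate of 16 and the push–pull C4–C6 bond ionises to zwitterion 17 (silyloxycarbenium ion at C4, 2-methoxy dienolate C3=C2–C1(O)=C6); C3 then adds to C4 with loss of the C3 proton to give dienol 18, which ketonises at C6 to 19 and is equilibrated by DBU to 20. The closest known reaction type is the acid-catalysed formal homo-Nazarov cyclisation of donor-substituted cyclopropyl vinyl ketones, established for aryl and heteroatom donors and for alpha-alkoxyvinyl ketones; the silyloxy donor is a substrate variation within that class. The six-membered ring closes in a 6-(enolendo)-exo-trig mode, a Prins-type addition of the enol ether carbon to the exocyclic C=O+ bond. C4 is controlled in a half-chair transition state in which the C5 chain is pseudoaxial to avoid A(1,2) strain with the C6 methyl of the planar dienolate and the bulky OTIPS group of the oxocarbenium ion points outward, so the new C–O bond ends cis to the chain (4R); C6 is set under thermodynamic control by the DBU equilibration, methyl trans to the chain (6R). The step needs cleavage of C4–C6 and no other ring bond (only this bond lies between donor and acceptor), C-closure through C3 in preference to O-closure or re-closure at C6 (both reversible, whereas attack by C3 is made irreversible by proton loss), and retention of C5 (it is not a reacting atom, and the low temperature and the hindered pyridine buffer disfavour enol ether formation from the carbenium ion and acid damage to the triene).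

Step 9
Reactants: 20 (4R,5R,6R)-5-farnesyl-2-methoxy-6-methyl-4-[(triisopropylsilyl)oxy]cyclohex-2-en-1-one
Product: 21 (4R,5R,6R)-5-farnesyl-4-hydroxy-2-methoxy-6-methylcyclohex-2-en-1-one
Conditions: Bu4NF, AcOH (1:1), THF, 0 °C → rt
Reagents that add atoms: none
Why: Fluoride-mediated silyl ether cleavage buffered with acetic acid should free the C4 alcohol without base-induced change at C6 or C4 and without harm to the methoxy enone or the triene, so the three stereocentres stay as set.

**Compound list**

1 | (2E,6E)-farnesyl bromide | BrC/C=C(\C)CC/C=C(\C)CCC=C(C)C | starting material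
2 | tert-butyl acetate | CC(=O)OC(C)(C)C | starting material
3 | lithium enolate of tert-butyl acetate | C=C(O[Li])OC(C)(C)C | intermediate (not isolated)
4 | tert-butyl (4E,8E)-5,9,13-trimethyltetradeca-4,8,12-trienoate | CC(C)(C)OC(=O)CC/C=C(\C)CC/C=C(\C)CCC=C(C)C | intermediate
5 | diisobutylaluminium hemiacetal formed from 4 (O-aluminated tert-butyl hemiacetal of 6) | CC(C)(C)OC(O[Al](CC(C)C)CC(C)C)CC/C=C(\C)CC/C=C(\C)CCC=C(C)C | intermediate (not isolated)
6 | (4E,8E)-5,9,13-trimethyltetradeca-4,8,12-trienal | O=CCC/C=C(\C)CC/C=C(\C)CCC=C(C)C | intermediate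
7 | triisopropyl{[(1Z,4E,8E)-5,9,13-trimethyltetradeca-1,4,8,12-tetraen-1-yl]oxy}silane | CC(C)[Si](O/C=C\C/C=C(\C)CC/C=C(\C)CCC=C(C)C)(C(C)C)C(C)C | intermediate
8 | ethyl diazoacetate | CCOC(=O)C=[N+]=[N-] | starting material
9 | ethyl (1R,2R,3R)-3-farnesyl-2-[(triisopropylsilyl)oxy]cyclopropane-1-carboxylate (ester trans to OTIPS and chain, which are cis to each other) | CCOC(=O)[C@H]1[C@H](O[Si](C(C)C)(C(C)C)C(C)C)[C@@H]1C/C=C(\C)CC/C=C(\C)CCC=C(C)C | intermediate
10 | lithium ester enolate of 9 (C1 planar, 2R,3R) | CCOC(O[Li])=C1[C@H](O[Si](C(C)C)(C(C)C)C(C)C)[C@@H]1C/C=C(\C)CC/C=C(\C)CCC=C(C)C | intermediate (not isolated)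
11 | ethyl (1S,2R,3R)-3-farnesyl-1-methyl-2-[(triisopropylsilyl)oxy]cyclopropane-1-carboxylate (methyl trans to OTIPS and chain) | CCOC(=O)[C@]1(C)[C@H](O[Si](C(C)C)(C(C)C)C(C)C)[C@@H]1C/C=C(\C)CC/C=C(\C)CCC=C(C)C | intermediate
12 | (1S,2R,3R)-3-farnesyl-N-methoxy-N,1-dimethyl-2-[(triisopropylsilyl)oxy]cyclopropane-1-carboxamide | CON(C)C(=O)[C@]1(C)[C@H](O[Si](C(C)C)(C(C)C)C(C)C)[C@@H]1C/C=C(\C)CC/C=C(\C)CCC=C(C)C | intermediate
13 | methyl vinyl ether | COC=C | starting material
14 | 1-methoxyvinyllithium | [Li]C(=C)OC | intermediate (not isolated)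
15 | lithium tetrahedral adduct of 12 and 14 (N-methoxy-N-methyl hemiaminal alkoxide, carbinol carbon undefined) | C=C(OC)C(O[Li])(N(C)OC)[C@]1(C)[C@H](O[Si](C(C)C)(C(C)C)C(C)C)[C@@H]1C/C=C(\C)CC/C=C(\C)CCC=C(C)C | intermediate (not isolated)
16 | 1-{(1S,2R,3R)-3-farnesyl-1-methyl-2-[(triisopropylsilyl)oxy]cyclopropyl}-2-methoxyprop-2-en-1-one | C=C(OC)C(=O)[C@]1(C)[C@H](O[Si](C(C)C)(C(C)C)C(C)C)[C@@H]1C/C=C(\C)CC/C=C(\C)CCC=C(C)C | intermediate (key-step precursor)
17 | ring-opened zwitterion: silyloxycarbenium ion at C4, (R)-C5, 2-methoxy dienolate C3=C2–C1(O−)=C6 (drawn without scandium) | C=C(OC)C([O-])=C(C)[C@@H](C/C=C(\C)CC/C=C(\C)CCC=C(C)C)C=[O+][Si](C(C)C)(C(C)C)C(C)C | intermediate (not isolated)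
18 | cyclic dienol (4R,5R): C1–OH, C1=C6 and C2=C3 double bonds, drawn as the free dienol of the scandium dienolate | COC1=C[C@H](O[Si](C(C)C)(C(C)C)C(C)C)[C@H](C/C=C(\C)CC/C=C(\C)CCC=C(C)C)C(C)=C1O | intermediate (not isolated)
19 | (4R,5R)-5-farnesyl-2-methoxy-6-methyl-4-[(triisopropylsilyl)oxy]cyclohex-2-en-1-one as the mixture of C6 epimers | COC1=C[C@H](O[Si](C(C)C)(C(C)C)C(C)C)[C@H](C/C=C(\C)CC/C=C(\C)CCC=C(C)C)C(C)C1=O | intermediate (not isolated)
20 | (4R,5R,6R)-5-farnesyl-2-methoxy-6-methyl-4-[(triisopropylsilyl)oxy]cyclohex-2-en-1-one | COC1=C[C@H](O[Si](C(C)C)(C(C)C)C(C)C)[C@H](C/C=C(\C)CC/C=C(\C)CCC=C(C)C)[C@@H](C)C1=O | intermediate (key-step product)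
21 | (4R,5R,6R)-5-farnesyl-4-hydroxy-2-methoxy-6-methylcyclohex-2-en-1-one | COC1=C[C@H](O)[C@H](C/C=C(\C)CC/C=C(\C)CCC=C(C)C)[C@@H](C)C1=O | target

**Step count and risks**

Total: 9 steps. Longest linear sequence: 9 steps (1 to 21).

Step 8. The addition of C3 to the silyloxycarbenium ion may show poor facial selectivity, since the preference rests only on allylic strain and the outward silyloxy group, and may close mainly to the 4,5-trans ring. The fallback sets C4 by substitution with inversion instead of in the ring closure. It sets out from 16: cyclisation and DBU equilibration are run as before and the 4,5-trans product, (4S,5R,6R)-5-farnesyl-2-methoxy-6-methyl-4-[(triisopropylsilyl)oxy]cyclohex-2-en-1-one F1, is separated and desilylated with Bu4NF/AcOH to (4S,5R,6R)-5-farnesyl-4-hydroxy-2-methoxy-6-methylcyclohex-2-en-1-one F2. Mitsunobu inversion (4-nitrobenzoic acid, PPh3, diisopropyl azodicarboxylate, THF, 0 °C) should give the (4R,5R,6R)-4-O-(4-nitrobenzoyl) ester F3. Methanolysis with K2CO3 in MeOH at 0 °C brings the route back at 21.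

Step 4. Facial discrimination of the copper carbene on the (Z)-enol ether may be insufficient, and any (E)-7 carried from step 3 would place the opposite configuration at the chain-bearing carbon; either process lowers the enantiomeric purity at C5, the one centre that is never corrected later. The fallback replaces asymmetric induction by resolution. It sets out from 7: cyclopropanation with 8 under achiral catalysis (Cu(acac)2, CH2Cl2, reflux, slow addition) should give the exo ester as the racemate, that is 9 together with ethyl (1S,2S,3S)-3-farnesyl-2-[(triisopropylsilyl)oxy]cyclopropane-1-carboxylate F4. Preparative chromatography on a chiral stationary phase separates the two, and the route is rejoined at 9.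

Step 6. Acyl substitution at the ester of 11, which sits on a fully substituted ring carbon flanked by two cis substituents, may be too slow, and forcing it invites desilylative opening of the cyclopropane. The fallback reaches the ketone through the aldehyde oxidation level. It sets out from 11: LiAlH4 (Et2O, 0 °C) should give {(1R,2R,3R)-3-farnesyl-1-methyl-2-[(triisopropylsilyl)oxy]cyclopropyl}methanol F5, and Dess–Martin periodinane buffered with NaHCO3 then gives (1S,2R,3R)-3-farnesyl-1-methyl-2-[(triisopropylsilyl)oxy]cyclopropane-1-carbaldehyde F6, which has no alpha hydrogen. Addition of 14 at −78 °C gives 1-{(1R,2R,3R)-3-farnesyl-1-methyl-2-[(triisopropylsilyl)oxy]cyclopropyl}-2-methoxyprop-2-en-1-ol F7 as a mixture of carbinol epimers, and a second buffered Dess–Martin oxidation returns the route at 16.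

**Further compounds**

F1 | step 8 | (4S,5R,6R)-5-farnesyl-2-methoxy-6-methyl-4-[(triisopropylsilyl)oxy]cyclohex-2-en-1-one | COC1=C[C@@H](O[Si](C(C)C)(C(C)C)C(C)C)[C@H](C/C=C(\C)CC/C=C(\C)CCC=C(C)C)[C@@H](C)C1=O
F2 | step 8 | (4S,5R,6R)-5-farnesyl-4-hydroxy-2-methoxy-6-methylcyclohex-2-en-1-one | COC1=C[C@@H](O)[C@H](C/C=C(\C)CC/C=C(\C)CCC=C(C)C)[C@@H](C)C1=O
F3 | step 8 | (4R,5R,6R)-4-O-(4-nitrobenzoyl) ester of 21 | COC1=C[C@H](OC(=O)c2ccc(cc2)[N+](=O)[O-])[C@H](C/C=C(\C)CC/C=C(\C)CCC=C(C)C)[C@@H](C)C1=O
F4 | step 4 | ethyl (1S,2S,3S)-3-farnesyl-2-[(triisopropylsilyl)oxy]cyclopropane-1-carboxylate (enantiomer of 9) | CCOC(=O)[C@@H]1[C@@H](O[Si](C(C)C)(C(C)C)C(C)C)[C@H]1C/C=C(\C)CC/C=C(\C)CCC=C(C)C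
F5 | step 6 | {(1R,2R,3R)-3-farnesyl-1-methyl-2-[(triisopropylsilyl)oxy]cyclopropyl}methanol | OC[C@]1(C)[C@H](O[Si](C(C)C)(C(C)C)C(C)C)[C@@H]1C/C=C(\C)CC/C=C(\C)CCC=C(C)C
F6 | step 6 | (1S,2R,3R)-3-farnesyl-1-methyl-2-[(triisopropylsilyl)oxy]cyclopropane-1-carbaldehyde | O=C[C@]1(C)[C@H](O[Si](C(C)C)(C(C)C)C(C)C)[C@@H]1C/C=C(\C)CC/C=C(\C)CCC=C(C)C
F7 | step 6 | 1-{(1R,2R,3R)-3-farnesyl-1-methyl-2-[(triisopropylsilyl)oxy]cyclopropyl}-2-methoxyprop-2-en-1-ol (carbinol epimers) | C=C(OC)C(O)[C@]1(C)[C@H](O[Si](C(C)C)(C(C)C)C(C)C)[C@@H]1C/C=C(\C)CC/C=C(\C)CCC=C(C)C
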